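## Retrosynthetic overview

- The tetronic acid ring (O1–C2–C3–C4–C5) is opened at C3–C4 by a Dieckmann disconnection, giving the acyclic methyl (2R)-2-(propanoyloxy) ester 23.
- Ester 23 is cut between the CH2 on the carbinol carbon and the methyl-bearing alkene carbon; the forward reaction is a nickel-catalysed decarboxylative alkenylation of redox-active ester 5 with alkenylzinc 22.
- Enabling feature: ring carbon C5 (the O-bearing stereocentre) carries ring carbon C4 and an exocyclic CH2 bonded directly to the trisubstituted alkene carbon C2' of the side chain. This O–CH(C)–CH2 unit is C2, C1 and C3 of (R)-malic acid, whose C4 carboxyl serves as a traceless activating group lost as CO2. C2' bears a methyl group and gives a configurationally stable E alkenylmetal.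
- Alkenylzinc 22 derives from (2E,6E)-farnesyl acetate: the isopropylidene terminus is excised (bromohydrin, epoxide, periodate), the 3-furylmethyl group is attached by a copper-catalysed Grignard coupling, and the aldehyde is taken to the methyl alkyne and then to the E iodide by hydrozirconation and iodination.
- Rings: the furan is bought as 3-furanmethanol; the tetronic acid ring is the only ring made and is closed in the last step.

Key step: step 13

Assumption: the C10 centre of the bromohydrin and epoxide is carried as a racemate, which is immaterial because that carbon becomes the aldehyde carbon in step 9; the only stereocentre of the target comes unchanged from (R)-malic acid.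

## Route

Step 1
Reactants: 1 (R)-malic acid; 2 propanoyl chloride
Product: 3 (3R)-2,5-dioxooxolan-3-yl propanoate (O-propanoylmalic anhydride)
Conditions: EtCOCl (neat, 4 equiv), 50 °C, 3 h; evaporate
Reagents that add atoms: none
Why: O-acylation and cyclodehydration through the mixed anhydride, the standard acyl chloride route to O-acylmalic anhydrides; no bond to the stereocentre is broken, so the (R) configuration is retained.

Step 2
Reactants: 3 (3R)-2,5-dioxooxolan-3-yl propanoate
Product: 4 (3R)-4-methoxy-4-oxo-3-(propanoyloxy)butanoic acid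
Conditions: MeOH (3 equiv), CH2Cl2, 0 °C to rt
Reagents that add atoms: methanol, CO
Why: Regioselective anhydride alcoholysis, in which methanol attacks the more electrophilic carbonyl next to the acyloxy-bearing carbon (as established for O-acetyl- and O-trifluoroacetylmalic anhydride), should give the 1-methyl ester with the C4 acid free.

Step 3
Reactants: 4 (3R)-4-methoxy-4-oxo-3-(propanoyloxy)butanoic acid
Product: 5 1-methyl 4-(4,5,6,7-tetrachloro-1,3-dioxoisoindolin-2-yl) (2R)-2-(propanoyloxy)butanedioate
Conditions: N-hydroxytetrachlorophthalimide, N,N'-diisopropylcarbodiimide, CH2Cl2, rt, 2 h (no amine base); short silica plug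
Reagents that add atoms: N-hydroxytetrachlorophthalimide, ON1C(=O)c2c(Cl)c(Cl)c(Cl)c(Cl)c2C1=O
Why: Carbodiimide (Steglich-type) esterification to the redox-active ester, run without amine base so that the β-propanoyloxy group is not eliminated to a fumarate.

Step 4
Reactants: 6 3-furanmethanol
Product: 7 3-(chloromethyl)furan
Conditions: SOCl2, pyridine, Et2O, 0 °C; used at once
Reagents that add atoms: thionyl chloride, O=S(Cl)Cl
Why: Deoxychlorination of a primary furylmethyl alcohol through its chlorosulfite (SN2), with pyridine buffering the HCl that would degrade the furan.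

Step 5
Reactants: 8 (2E,6E)-farnesyl acetate
Product: 9 (2E,6E)-10-bromo-11-hydroxy-3,7,11-trimethyldodeca-2,6-dien-1-yl acetate (racemic at C10)
Conditions: N-bromosuccinimide (1.1 equiv), THF/H2O, 0 °C
Reagents that add atoms: N-bromosuccinimide, O=C1CCC(=O)N1Br; water, O
Why: Terminal-selective bromohydrin formation of a polyprenyl acetate: the bromonium ion forms at the exposed, most electron-rich terminal alkene (the 2,3-alkene is deactivated by the allylic acetate) and water opens it at the tertiary carbon.

Step 6
Reactants: 9 (2E,6E)-10-bromo-11-hydroxy-3,7,11-trimethyldodeca-2,6-dien-1-yl acetate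
Product: 10 (2E,6E)-9-(3,3-dimethyloxiran-2-yl)-3,7-dimethylnona-2,6-dien-1-ol (racemic)
Conditions: K2CO3, MeOH, rt
Reagents that add atoms: none
Why: Intramolecular Williamson etherification of the bromohydrin to the epoxide, with concurrent base-catalysed methanolysis of the acetate.

Step 7
Reactants: 10 (2E,6E)-9-(3,3-dimethyloxiran-2-yl)-3,7-dimethylnona-2,6-dien-1-ol
Product: 12 2-[(3E,7E)-9-bromo-3,7-dimethylnona-3,7-dien-1-yl]-3,3-dimethyloxirane, via allylic mesylate 11 (not isolated)
Conditions: MsCl, Et3N, THF, −45 °C; then LiBr, THF, 0 °C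
Reagents that add atoms: lithium bromide, [Li+].[Br-]
Why: Mesylation followed by SN2 bromide displacement at the primary allylic carbon at low temperature, which should leave the alkene geometry and the trisubstituted epoxide untouched.

Step 8
Reactants: 7 3-(chloromethyl)furan; 12 2-[(3E,7E)-9-bromo-3,7-dimethylnona-3,7-dien-1-yl]-3,3-dimethyloxirane
Product: 14 3-[(3E,7E)-10-(3,3-dimethyloxiran-2-yl)-4,8-dimethyldeca-3,7-dien-1-yl]furan, via 3-furylmethylmagnesium chloride 13 (not isolated)
Conditions: 7, Mg, THF, 0 °C; then 12, Li2CuCl4 (5 mol %), THF, −78 to 0 °C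
Reagents that add atoms: none
Why: Kochi-type copper-catalysed Grignard coupling with a primary allylic bromide, which should proceed at the α carbon with retention of the E geometry, the catalyst suppressing ring attack by the furylmethyl Grignard reagent and the cold conditions sparing the epoxide.

Step 9
Reactants: 14 3-[(3E,7E)-10-(3,3-dimethyloxiran-2-yl)-4,8-dimethyldeca-3,7-dien-1-yl]furan
Product: 15 (4E,8E)-11-(furan-3-yl)-4,8-dimethylundeca-4,8-dienal
Conditions: H5IO6 (1.2 equiv), THF/H2O, 0 °C, 30 min
Reagents that add atoms: none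
Why: Periodic acid epoxide hydrolysis and glycol cleavage (Malaprade oxidation) excises the isopropylidene terminus as acetone, the short cold exposure being tolerable for a 3-alkylfuran.

Step 10
Reactants: 15 (4E,8E)-11-(furan-3-yl)-4,8-dimethylundeca-4,8-dienal
Product: 16 3-[(3E,7E)-12,12-dibromo-4,8-dimethyldodeca-3,7,11-trien-1-yl]furan
Conditions: CBr4, PPh3, Zn dust, CH2Cl2, rt (reagent preformed); then 15, 0 °C to rt
Reagents that add atoms: carbon tetrabromide, BrC(Br)(Br)Br
Why: Ramirez–Corey–Fuchs dibromo-olefination (Wittig reaction of Ph3P=CBr2), in the zinc modification that keeps Ph3PBr2 and HBr away from the furan and the trisubstituted alkenes.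

Step 11
Reactants: 16 3-[(3E,7E)-12,12-dibromo-4,8-dimethyldodeca-3,7,11-trien-1-yl]furan
Product: 18 3-[(3E,7E)-4,8-dimethyltrideca-3,7-dien-11-yn-1-yl]furan, via lithium acetylide 17 (not isolated)
Conditions: n-BuLi (2.1 equiv), THF, −78 °C, 1 h; then MeI, −78 °C to rt
Reagents that add atoms: iodomethane, CI
Why: Second stage of the Corey–Fuchs alkyne synthesis (Br/Li exchange, Fritsch–Buttenberg–Wiechell rearrangement, deprotonation) followed by C-methylation of the lithium acetylide; at −78 °C n-BuLi should not metalate the furan.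

Step 12
Reactants: 18 3-[(3E,7E)-4,8-dimethyltrideca-3,7-dien-11-yn-1-yl]furan
Product: 20 3-[(3E,7E,11E)-12-iodo-4,8-dimethyltrideca-3,7,11-trien-1-yl]furan, via alkenylzirconocene chloride 19 (not isolated)
Conditions: Cp2Zr(H)Cl (2.0 equiv), THF, 50 °C, 1 h; then I2, THF, −20 °C
Reagents that add atoms: iodine, II
Why: Schwartz hydrozirconation (syn addition of Zr–H) under thermodynamic control, the excess hydride equilibrating the regioisomers toward zirconium on the less hindered methyl-bearing carbon, followed by iodinolysis with retention, which sets the 11E geometry (iodine cis to H) while the trisubstituted alkenes and the furan stay inert.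

Step 13
Reactants: 20 3-[(3E,7E,11E)-12-iodo-4,8-dimethyltrideca-3,7,11-trien-1-yl]furan; 5 1-methyl 4-(4,5,6,7-tetrachloro-1,3-dioxoisoindolin-2-yl) (2R)-2-(propanoyloxy)butanedioate
Product: 23 methyl (2R,4E,8E,12E)-15-(furan-3-yl)-4,8,12-trimethyl-2-(propanoyloxy)pentadeca-4,8,12-trienoate, via alkenyllithium 21 (not isolated), via alkenylzinc chloride 22 (not isolated)
Conditions: 20 (1.5 equiv), t-BuLi (3.0 equiv), Et2O, −78 °C; ZnCl2 (1.6 equiv), THF, −78 °C to rt; then 5 (1.0 equiv), Ni(acac)2 (10 mol %), 2,2'-bipyridine (10 mol %), THF/DMF, rt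
Reagents that add atoms: none
Why: Nickel-catalysed decarboxylative alkenylation (a Negishi-type radical cross-coupling of a redox-active ester): iodine–lithium exchange and transmetalation give alkenylzinc 22, low-valent nickel transfers one electron to the tetrachlorophthalimide ester of 5, which loses the phthalimide anion and CO2 to give the primary radical CH2–CH(OCOEt)CO2Me, and this radical is captured by the alkenylnickel species formed from 22 before reductive elimination forges the CH2–C(Me)= bond. The closest known reaction type is the Ni(acac)2/bipyridine coupling of primary alkyl N-hydroxyphthalimide-type esters with alkenylzinc halides, α-substituted ones included, which proceeds with retention of alkene geometry. No ring is closed in this step. No new stereocentre arises: the (R) centre of 5 is adjacent to, not at, the radical carbon and is carried through unchanged, and the 12E geometry is transferred from iodide 20 because alkenyllithium 21, alkenylzinc 22 and the alkenylnickel intermediate are configurationally stable. The step needs cross-coupling to outrun loss of the β-propanoyloxy group and attack at the two ordinary esters; this should be secured by the non-basic, ester-tolerant organozinc, by the absence of amine base and by fast radical capture and reductive elimination at nickel, a 1,2-acyloxy shift of the radical being slow at room temperature.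

Step 14
Reactants: 23 methyl (2R,4E,8E,12E)-15-(furan-3-yl)-4,8,12-trimethyl-2-(propanoyloxy)pentadeca-4,8,12-trienoate
Product: 24 (5R)-5-[(2E,6E,10E)-13-(furan-3-yl)-2,6,10-trimethyltrideca-2,6,10-trien-1-yl]-4-hydroxy-3-methylfuran-2(5H)-one (target, CNP0244252.4)
Conditions: LiN(SiMe3)2 (2.5 equiv), THF, −78 to −20 °C; then cold 1 M HCl
Reagents that add atoms: none
Why: Dieckmann (intramolecular Claisen) condensation, in which the bulky amide base deprotonates the unhindered propanoyl CH2, the enolate closes the five-membered ring 5-exo-trig onto the methyl ester carbonyl (new C3–C4 bond) and methoxide loss gives the stable lithium tetronate, a closure precedented for O-acyl lactates and malates with the C5 configuration retained.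

## Compound list

1 | (R)-malic acid | OC(=O)C[C@@H](O)C(O)=O | starting material
2 | propanoyl chloride | CCC(Cl)=O | starting material
3 | (3R)-2,5-dioxooxolan-3-yl propanoate | O=C1C[C@@H](OC(=O)CC)C(=O)O1 | intermediate
4 | (3R)-4-methoxy-4-oxo-3-(propanoyloxy)butanoic acid | OC(=O)C[C@@H](OC(=O)CC)C(=O)OC | intermediate
5 | 1-methyl 4-(4,5,6,7-tetrachloro-1,3-dioxoisoindolin-2-yl) (2R)-2-(propanoyloxy)butanedioate | O=C(C[C@@H](OC(=O)CC)C(=O)OC)ON1C(=O)c2c(Cl)c(Cl)c(Cl)c(Cl)c2C1=O | intermediate
6 | 3-furanmethanol | OCc1ccoc1 | starting material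
7 | 3-(chloromethyl)furan | ClCc1ccoc1 | intermediate
8 | (2E,6E)-farnesyl acetate | CC(C)=CCC/C(C)=C/CC/C(C)=C/COC(C)=O | starting material
9 | (2E,6E)-10-bromo-11-hydroxy-3,7,11-trimethyldodeca-2,6-dien-1-yl acetate (racemic) | CC(C)(O)C(Br)CC/C(C)=C/CC/C(C)=C/COC(C)=O | intermediate
10 | (2E,6E)-9-(3,3-dimethyloxiran-2-yl)-3,7-dimethylnona-2,6-dien-1-ol (racemic) | CC1(C)OC1CC/C(C)=C/CC/C(C)=C/CO | intermediate
11 | (2E,6E)-9-(3,3-dimethyloxiran-2-yl)-3,7-dimethylnona-2,6-dien-1-yl methanesulfonate | CC1(C)OC1CC/C(C)=C/CC/C(C)=C/COS(C)(=O)=O | intermediate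
12 | 2-[(3E,7E)-9-bromo-3,7-dimethylnona-3,7-dien-1-yl]-3,3-dimethyloxirane (racemic) | CC1(C)OC1CC/C(C)=C/CC/C(C)=C/CBr | intermediate
13 | 3-furylmethylmagnesium chloride | Cl[Mg]Cc1ccoc1 | intermediate
14 | 3-[(3E,7E)-10-(3,3-dimethyloxiran-2-yl)-4,8-dimethyldeca-3,7-dien-1-yl]furan (racemic) | CC1(C)OC1CC/C(C)=C/CC/C(C)=C/CCc1ccoc1 | intermediate
15 | (4E,8E)-11-(furan-3-yl)-4,8-dimethylundeca-4,8-dienal | O=CCC/C(C)=C/CC/C(C)=C/CCc1ccoc1 | intermediate
16 | 3-[(3E,7E)-12,12-dibromo-4,8-dimethyldodeca-3,7,11-trien-1-yl]furan | BrC(Br)=CCC/C(C)=C/CC/C(C)=C/CCc1ccoc1 | intermediate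
17 | lithium acetylide of 3-[(3E,7E)-4,8-dimethyldodeca-3,7-dien-11-yn-1-yl]furan | [Li]C#CCC/C(C)=C/CC/C(C)=C/CCc1ccoc1 | intermediate
18 | 3-[(3E,7E)-4,8-dimethyltrideca-3,7-dien-11-yn-1-yl]furan | CC#CCC/C(C)=C/CC/C(C)=C/CCc1ccoc1 | intermediate
19 | chloro[(2E,6E,10E)-13-(furan-3-yl)-6,10-dimethyltrideca-2,6,10-trien-2-yl]zirconocene | Cl[Zr](C1C=CC=C1)(C1C=CC=C1)/C(C)=C/CC/C(C)=C/CC/C(C)=C/CCc1ccoc1 | intermediate
20 | 3-[(3E,7E,11E)-12-iodo-4,8-dimethyltrideca-3,7,11-trien-1-yl]furan | I/C(C)=C/CC/C(C)=C/CC/C(C)=C/CCc1ccoc1 | intermediate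
21 | [(2Z,6E,10E)-13-(furan-3-yl)-6,10-dimethyltrideca-2,6,10-trien-2-yl]lithium | [Li]/C(C)=C/CC/C(C)=C/CC/C(C)=C/CCc1ccoc1 | intermediate
22 | [(2E,6E,10E)-13-(furan-3-yl)-6,10-dimethyltrideca-2,6,10-trien-2-yl]zinc chloride | Cl[Zn]/C(C)=C/CC/C(C)=C/CC/C(C)=C/CCc1ccoc1 | intermediate
23 | methyl (2R,4E,8E,12E)-15-(furan-3-yl)-4,8,12-trimethyl-2-(propanoyloxy)pentadeca-4,8,12-trienoate | COC(=O)[C@@H](C/C(C)=C/CC/C(C)=C/CC/C(C)=C/CCc1ccoc1)OC(=O)CC | intermediate
24 | (5R)-5-[(2E,6E,10E)-13-(furan-3-yl)-2,6,10-trimethyltrideca-2,6,10-trien-1-yl]-4-hydroxy-3-methylfuran-2(5H)-one | CC1=C(O)[C@@H](C/C(C)=C/CC/C(C)=C/CC/C(C)=C/CCc2ccoc2)OC1=O | target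

## Step count and risks

Total step count: 14. Longest linear sequence: 10 steps (steps 5 to 14, from (2E,6E)-farnesyl acetate 8).

Steps most likely to fail:

1. Step 13 (key coupling). The β-propanoyloxy group may be lost (elimination from the activated ester or from an alkylnickel intermediate), the radical may be reduced to the C–H compound, or the alkenylzinc may homocouple, so that little cross-coupled product forms. The fallback is a polar epoxide opening that makes the same bond. It sets out from iodide 20, which would be converted (t-BuLi, Et2O, −78 °C; then MgBr2·OEt2) into the alkenylmagnesium bromide and added with catalytic CuI at −40 °C to commercial methyl (2R)-oxirane-2-carboxylate. Attack at the CH2 terminus of the epoxide leaves the stereocentre untouched and should give methyl (2R,4E,8E,12E)-15-(furan-3-yl)-2-hydroxy-4,8,12-trimethylpentadeca-4,8,12-trienoate F1. O-Acylation with propanoic anhydride, pyridine and catalytic DMAP comes back to the route at 23.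

2. Step 12 (hydrozirconation and iodination). Regiochemical equilibration of the alkenylzirconium may stay incomplete (zirconium partly on the inner alkyne carbon), or chain alkenes may be slowly hydrozirconated and isomerised, giving iodide isomers that are hard to separate. The fallback is a silicon-directed hydroalumination, in which the regiochemistry is fixed by the silyl group. It sets out from dibromo-olefin 16. n-BuLi followed by Me3SiCl should give 3-[(3E,7E)-4,8-dimethyl-12-(trimethylsilyl)dodeca-3,7-dien-11-yn-1-yl]furan F2. i-Bu2AlH in heptane (trans-hydroalumination, aluminium on the silyl-bearing carbon), then MeLi and MeI (methylation of the alkenylalanate with retention), should give 3-[(3E,7E,11E)-4,8-dimethyl-12-(trimethylsilyl)trideca-3,7,11-trien-1-yl]furan F3. ipso-Iododesilylation with N-iodosuccinimide in MeCN/ClCH2CN at 0 °C (retention) comes back to the route at 20.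

3. Step 14 (Dieckmann closure). Competing deprotonation at C2 of 23 (α to the methyl ester) may cause partial epimerisation or acyl migration instead of ring closure, on the most valuable intermediate. The fallback closes the ring before the coupling and sets out from acid 4.
   - tert-Butyl 2,2,2-trichloroacetimidate with catalytic BF3·OEt2 should give 4-tert-butyl 1-methyl (2R)-2-(propanoyloxy)butanedioate F4.
   - LiN(SiMe3)2 in THF at −78 °C should close tert-butyl 2-[(2R)-3-hydroxy-4-methyl-5-oxo-2,5-dihydrofuran-2-yl]acetate F5, whose optical purity can be checked and raised by crystallisation at this early stage.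
   - Mitsunobu O-allylation (allyl alcohol, PPh3, diisopropyl azodicarboxylate) should give tert-butyl 2-[(2R)-4-methyl-5-oxo-3-(prop-2-en-1-yloxy)-2,5-dihydrofuran-2-yl]acetate F6.
   - CF3CO2H in CH2Cl2 should give 2-[(2R)-4-methyl-5-oxo-3-(prop-2-en-1-yloxy)-2,5-dihydrofuran-2-yl]acetic acid F7.
   - N-Hydroxytetrachlorophthalimide and N,N'-diisopropylcarbodiimide should give the redox-active ester 4,5,6,7-tetrachloro-1,3-dioxoisoindolin-2-yl 2-[(2R)-4-methyl-5-oxo-3-(prop-2-en-1-yloxy)-2,5-dihydrofuran-2-yl]acetate F8.
   - Coupling with alkenylzinc 22 under the conditions of step 13 should give (5R)-5-[(2E,6E,10E)-13-(furan-3-yl)-2,6,10-trimethyltrideca-2,6,10-trien-1-yl]-3-methyl-4-(prop-2-en-1-yloxy)furan-2(5H)-one F9.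
   - Deallylation with Pd(PPh3)4 (zerovalent palladium) and morpholine comes back to the route at 24.

Further compounds
F1 | step 13 | methyl (2R,4E,8E,12E)-15-(furan-3-yl)-2-hydroxy-4,8,12-trimethylpentadeca-4,8,12-trienoate | COC(=O)[C@H](O)C/C(C)=C/CC/C(C)=C/CC/C(C)=C/CCc1ccoc1
F2 | step 12 | 3-[(3E,7E)-4,8-dimethyl-12-(trimethylsilyl)dodeca-3,7-dien-11-yn-1-yl]furan | C[Si](C)(C)C#CCC/C(C)=C/CC/C(C)=C/CCc1ccoc1
F3 | step 12 | 3-[(3E,7E,11E)-4,8-dimethyl-12-(trimethylsilyl)trideca-3,7,11-trien-1-yl]furan | C[Si](C)(C)/C(C)=C/CC/C(C)=C/CC/C(C)=C/CCc1ccoc1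
F4 | step 14 | 4-tert-butyl 1-methyl (2R)-2-(propanoyloxy)butanedioate | CC(C)(C)OC(=O)C[C@@H](OC(=O)CC)C(=O)OC
F5 | step 14 | tert-butyl 2-[(2R)-3-hydroxy-4-methyl-5-oxo-2,5-dihydrofuran-2-yl]acetate | CC1=C(O)[C@@H](CC(=O)OC(C)(C)C)OC1=O
F6 | step 14 | tert-butyl 2-[(2R)-4-methyl-5-oxo-3-(prop-2-en-1-yloxy)-2,5-dihydrofuran-2-yl]acetate | CC1=C(OCC=C)[C@@H](CC(=O)OC(C)(C)C)OC1=O
F7 | step 14 | 2-[(2R)-4-methyl-5-oxo-3-(prop-2-en-1-yloxy)-2,5-dihydrofuran-2-yl]acetic acid | CC1=C(OCC=C)[C@@H](CC(O)=O)OC1=O
F8 | step 14 | 4,5,6,7-tetrachloro-1,3-dioxoisoindolin-2-yl 2-[(2R)-4-methyl-5-oxo-3-(prop-2-en-1-yloxy)-2,5-dihydrofuran-2-yl]acetate | CC1=C(OCC=C)[C@@H](CC(=O)ON2C(=O)c3c(Cl)c(Cl)c(Cl)c(Cl)c3C2=O)OC1=O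
F9 | step 14 | (5R)-5-[(2E,6E,10E)-13-(furan-3-yl)-2,6,10-trimethyltrideca-2,6,10-trien-1-yl]-3-methyl-4-(prop-2-en-1-yloxy)furan-2(5H)-one | CC1=C(OCC=C)[C@@H](C/C(C)=C/CC/C(C)=C/CC/C(C)=C/CCc2ccoc2)OC1=O
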